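The earlier runs and the new flask were generated by integration for substances that don't exist; scatter was added.

**The count.** Tris adduct takes 3 gas additions per molecule of starting material, so I counted gas in fractions of the charge.

| flask | starting material | gas | remark | time |
|---|---|---|---|---|
| birch | 0.11 M | 78 mM (held) | run made earlier |  |
| ash | 2.2 M | 78 mM (held) | run made earlier |  |
| theta | 2.5 M | 78 mM (held) |  | 3.0 h |
| epsilon | 0.40 M | 78 mM (held) |  | 3.0 h |
| eta | 0.80 M | 78 mM (held) |  | 3.0 h |
| beta | 0.20 M | 78 mM (held) |  | 3.0 h |

| run | time / h | tris adduct / % | starting material / % |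
|---|---|---|---|
| birch | 0.200 | 0 | 43 |
| birch | 0.667 | 4 | 4 |
| birch | 1.00 | 14 | 1 |
| birch | 1.50 | 25 | 2 |
| birch | 2.50 | 49 | 0 |
| birch | 3.00 | 61 | 0 |
| ash | 0.250 | 1 | 70 |
| ash | 0.417 | 0 | 59 |
| ash | 0.667 | 0 | 50 |
| ash | 1.00 | 2 | 44 |
| ash | 2.00 | 0 | 30 |
| ash | 3.00 | 3 | 20 |

(scatter of a reading: 1.5 percentage points)

* ranking by amount of tris adduct, in percent of the starting material charged, from high to low, at 3.0 h (theta / epsilon / eta / beta)
* the amount of tris adduct, in percent of the starting material charged of the flask you put first, at 3.0 h
* the amount of tris adduct, in percent of the starting material charged of the flask you put last, at 3.0 h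

- at the start none of the gas is in solution

**Gas uptake.** Ash lost 80.0% of its charge in 3.00 h. Counting one gas per molecule lost, I read a gas uptake, the gas entering a litre per hour, of 0.587 M h⁻¹. Ash's early burst may not be gas, so this reading is rough.

**Two extremes.** In the rich extreme, gas stands at saturation and each flask follows birch, whose tris adduct rose by 0.235 h⁻¹ of the charge. In the starved extreme, gas reacts on arrival, so tris adduct starts after two charges of gas have entered. I called that time the gas delay: twice the charge over the uptake.

**Between them.** Birch's first reading gave starting material a rate constant of 4.22 h⁻¹. Beta's early demand was therefore 0.844 M h⁻¹, above the uptake. Its late demand for tris adduct was 0.0470 M h⁻¹, far below the uptake. So I expected beta to start near the starved extreme and drift towards the rich one, and I started birch's slope after the delay. Birch's delay reckons to 0.375 h, and its tris line crosses zero at 0.404 h. Those two come from different runs.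

My line gave beta 54.5%. Theta's delay of 8.52 h is longer than the run, so my line gave it none.

**The forecast.** It ranked beta > epsilon > eta > theta, as the delays do. It put beta at 46% (34% to 57%) and theta at 2% (0.5% to 4%), on the ground that “the effective rate falls as concentration rises”. My beta stood above its figure.

**The result.** The order was beta > epsilon > eta > theta, as in the forecast, with beta at 54.3% and theta at 0.498%. At 1.50 h, later than beta's delay of 0.682 h, beta held 72.8% as double product, with reagent at 0.0633 M.

    tris adduct → over-reaction product (k = 2.70 × 10⁻⁵ min⁻¹)
    starting material ⇌ dormant form (K = 0.570, k = 0.0280 min⁻¹)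
    reagent + double product → tris adduct + released group (k = 0.0950 M⁻¹ min⁻¹)
    starting material + reagent → first product + released group (k = 2.10 M⁻¹ min⁻¹)
    reagent + first product → double product + released group (k = 1.10 M⁻¹ min⁻¹)
    gas ⇌ reagent, rate k6*(csat - [reagent]) (kL = 0.150 min⁻¹)

**A neighbour.** This flask is beta with 0.34 M of starting material. Its delay is 1.16 h, so birch's slope gives 43.3%. The computed flask held 44.5% of tris adduct.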